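**Plan**

1. Numbering used below: piperazine N1–C2H(CH2–ring A)–C3H2–N4–C5H(CH2–ring B)–C6H2. Ring A is the phenol ring that bears the guanine; ring B is the para-phenylene ring.
2. Retrosynthesis: the purine imidazole ring is opened at C8 (salicylaldehyde + 2,5,6-triaminopyrimidin-4(3H)-one). Then C2–C3 and N4–C5 are cut in one stroke, which lifts C3–N4 out as N-benzylmethanimine. Then the ring A–O bond of the diaryl ether and the N1–C6 amide bond are cut.
3. Enabling feature: C2 lies between N1 and the benzylic carbon of ring A, and C5 lies next to C6. With that benzylic carbon as a ketone, C2 is an enolisable nucleophile; with C6 as a lactam carbonyl, a C5 sulfonate is an SN2 electrophile. The four atoms C2–N1–C6–C5 thus act as a 1,4-dipole equivalent toward the C=N unit, and both helper carbonyls are reduced away later.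
4. Forward order: amide; then the 14-membered ring (ring A–CO–C2–N1–C6–C5–CH2–ring B–O) by Ullmann coupling; then the piperazinone ring across it; then reductions, phenol release, formylation, purine ring, N-debenzylation.
5. Stereochemistry: C5 comes from D-tyrosine (hydroxy-deamination with retention, then SN2 inversion by N4). C2 is epimerisable beside the ketone and should settle cis to C5, because only the cis-2,5 bridge fits the 14-membered ring.

Key step: step 7

Remark on the chemistry: 17 is used as its commercial sulfate, and the guanine is drawn in the tautomer of the target SMILES.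

**Route**

Step 1
Reactants: 1 1-(3-bromo-4-methoxyphenyl)ethanone
Product: 2 2-bromo-1-(3-bromo-4-methoxyphenyl)ethanone
Conditions: CuBr2 (2 equiv), EtOAc/CHCl3, reflux
Reagents that add atoms: copper dibromide, Br[Cu]Br
Why: α-Bromination of an aryl methyl ketone with CuBr2 should stop at the monobromide and leave the acyl-deactivated anisole ring untouched.

Step 2
Reactants: 2 2-bromo-1-(3-bromo-4-methoxyphenyl)ethanone; 3 benzylamine
Product: 4 2-(benzylamino)-1-(3-bromo-4-methoxyphenyl)ethanone hydrochloride
Conditions: BnNH2 (3 equiv), THF, 0 °C; then HCl, Et2O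
Reagents that add atoms: hydrogen chloride, Cl
Why: SN2 amination of a phenacyl bromide with excess primary amine should give the secondary amine, and isolation as the salt prevents self-condensation of the α-amino ketone.

Step 3
Reactants: 5 D-tyrosine
Product: 6 (R)-2-hydroxy-3-(4-hydroxyphenyl)propanoic acid
Conditions: NaNO2, 1 M H2SO4, 0 °C to rt
Reagents that add atoms: water, O
Why: Diazotisation with hydroxy-deamination of an α-amino acid runs with net retention (double inversion through the α-lactone), so the (R) centre of D-tyrosine becomes the (R) carbinol that is later C5.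

Step 4
Reactants: 4 2-(benzylamino)-1-(3-bromo-4-methoxyphenyl)ethanone hydrochloride; 6 (R)-2-hydroxy-3-(4-hydroxyphenyl)propanoic acid
Product: 7 (R)-N-benzyl-N-[2-(3-bromo-4-methoxyphenyl)-2-oxoethyl]-2-hydroxy-3-(4-hydroxyphenyl)propanamide
Conditions: EDC·HCl, HOBt, iPr2NEt, DMF, 0 °C to rt
Reagents that add atoms: none
Why: Carbodiimide/HOBt amide coupling in which the amine freed in place should outcompete the two hydroxyl groups for the active ester, with no bond to the stereocentre touched.

Step 5
Reactants: 7 (R)-N-benzyl-N-[2-(3-bromo-4-methoxyphenyl)-2-oxoethyl]-2-hydroxy-3-(4-hydroxyphenyl)propanamide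
Product: 8 (R)-hydroxy keto macrolactam (14-membered ring: ring A–C(=O)–C2H2–N1(Bn)–C6(=O)–C5H(OH)–CH2–ring B–O–ring A C3)
Conditions: CuI, N,N-dimethylglycine·HCl, Cs2CO3, 1,4-dioxane (3 mM), 100 °C
Reagents that add atoms: none
Why: Intramolecular Ullmann diaryl ether coupling, a reaction type that has closed this same 14-membered meta,para-bridged ring in tyrosine-derived macrocycles; the phenoxide is the only competent nucleophile, the tertiary N-benzyl amide can adopt the cis rotamer that brings the rings together, and the C5 carbinol is not acidic enough to epimerise.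

Step 6
Reactants: 8 (R)-hydroxy keto macrolactam
Product: 9 C5 4-nitrobenzenesulfonate of 8 (C5 still R)
Conditions: 4-O2NC6H4SO2Cl, Et3N, DMAP (cat.), CH2Cl2, 0 °C
Reagents that add atoms: 4-nitrobenzenesulfonyl chloride, O=S(=O)(Cl)c1ccc(cc1)[N+](=O)[O-]
Why: O-Sulfonylation of the only free hydroxyl (the phenol was consumed in step 5) gives an α-sulfonyloxy amide, a class that is configurationally stable and is displaced by amines with inversion.

Step 7
Reactants: 9 C5 4-nitrobenzenesulfonate of 8; 10 1,3,5-tribenzyl-1,3,5-triazinane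
Product: 12 cis-bridged N1,N4-dibenzyl keto piperazinone (C6=O; ring-A C=O on C2; C5 S), via Mannich base 11 (not isolated)
Conditions: 10 (0.4 equiv), CF3CO2H (1.5 equiv), MeCN (5 mM), 50 °C; then iPr2NEt (5 equiv), 60 °C
Reagents that add atoms: none
Why: Proposed new method: acid cracks triazinane 10 to N-benzylmethaniminium, the enol of the aryl ketone attacks it at C2 (Mannich, C2–C3 bond), and after basification the freed secondary amine N4 displaces the C5 sulfonate across the macrocycle (N4–C5 bond), a formal [4+2] union of a C=N unit with the C2–N1–C6–C5 1,4-dipole equivalent. The closest known reaction types are the Mannich reaction of enolisable ketones with 1,3,5-triazinanes as formaldimine sources and the SN2 amination of α-sulfonyloxy carbonyl compounds. The piperazinone ring closes 6-exo-tet. C5 is set by inversion of the (R)-sulfonate to (S); C2 is set under thermodynamic control, since it epimerises through the enol and only the epimer that gives the cis-2,5 bridge (both ring hydrogens outside the bicycle) can close within the 14-membered ring. The step needs C- over O-alkylation of the enol and N-alkylation over elimination; the acidic Mannich stage (enol, one enolisable carbon only), the tertiary N1-benzyl amide (no N–H for aminal or oxazole formation), the hindered weak base and one equivalent of imine (against double aminomethylation) should secure this.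

Step 8
Reactants: 12 cis-bridged N1,N4-dibenzyl keto piperazinone
Product: 13 (2S,5S)-N1,N4-dibenzyl bridged piperazin-6-one (ring-A C=O now CH2)
Conditions: Et3SiH, CF3CO2H, 50 °C
Reagents that add atoms: none
Why: Ionic hydrogenation of a para-alkoxyaryl ketone to the methylene, known for α-acylamino aryl ketones, removes the activating carbonyl while the lactam and N-benzyl groups are inert and the macrocycle keeps C2 cis.

Step 9
Reactants: 13 (2S,5S)-N1,N4-dibenzyl bridged piperazin-6-one
Product: 14 (2S,5S)-N1,N4-dibenzyl piperazine macrocycle, ring-A O-methyl ether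
Conditions: LiAlH4, THF, reflux
Reagents that add atoms: none
Why: Hydride reduction of a tertiary lactam to the amine removes the second helper carbonyl without touching the diaryl ether or either stereocentre.

Step 10
Reactants: 14 (2S,5S)-N1,N4-dibenzyl piperazine macrocycle, ring-A O-methyl ether
Product: 15 (2S,5S)-N1,N4-dibenzyl piperazine macrocycle, ring-A phenol
Conditions: BBr3 (excess), CH2Cl2, -78 °C to rt
Reagents that add atoms: none
Why: Lewis acid cleavage of an aryl methyl ether with BBr3 spares diaryl ethers and tertiary N-benzyl amines.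

Step 11
Reactants: 15 (2S,5S)-N1,N4-dibenzyl piperazine macrocycle, ring-A phenol
Product: 16 ring-A salicylaldehyde (CHO ortho to OH, at the only free ortho position)
Conditions: MgCl2, Et3N, (CH2O)n, MeCN, reflux
Reagents that add atoms: paraformaldehyde (formaldehyde), C=O
Why: Magnesium phenoxide-directed ortho-formylation (Casnati–Skattebøl type) is ortho-specific, only one ortho position is open, and the two nitrogens are tertiary so they cannot enter Mannich chemistry with formaldehyde.

Step 12
Reactants: 16 ring-A salicylaldehyde; 17 2,5,6-triaminopyrimidin-4(3H)-one sulfate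
Product: 19 N1,N4-dibenzyl guanipiperazine A, via Schiff base 18 (not isolated)
Conditions: NaOAc, DMSO, 80 °C; then air (O2), 110 °C
Reagents that add atoms: none
Why: Traube-type purine synthesis in which the most nucleophilic 5-NH2 condenses with the aldehyde, the 6-NH2 closes the aminal, and aerobic dehydrogenation aromatises the imidazole ring to the 8-arylguanine.

Step 13
Reactants: 19 N1,N4-dibenzyl guanipiperazine A
Product: 20 guanipiperazine A
Conditions: H2 (4 bar), Pd(OH)2/C, AcOH/MeOH, 40 °C
Reagents that add atoms: none
Why: Hydrogenolysis of the two N-benzyl groups should spare the ring C–N bonds (homobenzylic, not benzylic), the diaryl ether and the guanine.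

**Compound list**

1 | 1-(3-bromo-4-methoxyphenyl)ethanone | CC(=O)c1ccc(OC)c(Br)c1 | starting material
2 | 2-bromo-1-(3-bromo-4-methoxyphenyl)ethanone | BrCC(=O)c1ccc(OC)c(Br)c1 | intermediate
3 | benzylamine | NCc1ccccc1 | starting material
4 | 2-(benzylamino)-1-(3-bromo-4-methoxyphenyl)ethanone hydrochloride | Cl.O=C(CNCc1ccccc1)c1ccc(OC)c(Br)c1 | intermediate
5 | D-tyrosine | N[C@H](Cc1ccc(O)cc1)C(=O)O | starting material
6 | (R)-2-hydroxy-3-(4-hydroxyphenyl)propanoic acid | O[C@H](Cc1ccc(O)cc1)C(=O)O | intermediate
7 | (R)-N-benzyl-N-[2-(3-bromo-4-methoxyphenyl)-2-oxoethyl]-2-hydroxy-3-(4-hydroxyphenyl)propanamide | O[C@H](Cc1ccc(O)cc1)C(=O)N(Cc1ccccc1)CC(=O)c1ccc(OC)c(Br)c1 | intermediate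
8 | (R)-hydroxy keto macrolactam: 14-membered ring, ring B para-O bonded to ring A C3 (ortho to OMe), N1-benzyl, C5 (R) carbinol | O[C@@H]1Cc2ccc(cc2)Oc2cc(ccc2OC)C(=O)CN(Cc2ccccc2)C1=O | intermediate
9 | C5 4-nitrobenzenesulfonate of 8, C5 (R) | O=S(=O)(O[C@@H]1Cc2ccc(cc2)Oc2cc(ccc2OC)C(=O)CN(Cc2ccccc2)C1=O)c1ccc(cc1)[N+](=O)[O-] | intermediate
10 | 1,3,5-tribenzyl-1,3,5-triazinane | C1N(Cc2ccccc2)CN(Cc2ccccc2)CN1Cc1ccccc1 | starting material
11 | Mannich base: 9 carrying CH2NHBn on C2 (both C2 epimers, equilibrating; C5 R) | O=S(=O)(O[C@@H]1Cc2ccc(cc2)Oc2cc(ccc2OC)C(=O)C(CNCc2ccccc2)N(Cc2ccccc2)C1=O)c1ccc(cc1)[N+](=O)[O-] | intermediate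
12 | cis-bridged keto piperazinone: N1,N4-dibenzyl, C6=O, ring-A C=O on C2, C5 (S), C2–H cis to C5–H (C2 descriptor R only because of the ketone) | COc1ccc2cc1Oc1ccc(cc1)C[C@H]3C(=O)N(Cc4ccccc4)[C@H](CN3Cc4ccccc4)C2=O | intermediate
13 | (2S,5S)-N1,N4-dibenzyl bridged piperazin-6-one, ring-A O-methyl ether | COc1ccc2cc1Oc1ccc(cc1)C[C@H]3C(=O)N(Cc4ccccc4)[C@H](CN3Cc4ccccc4)C2 | intermediate
14 | (2S,5S)-N1,N4-dibenzyl piperazine macrocycle, ring-A O-methyl ether | COc1ccc2cc1Oc1ccc(cc1)C[C@H]3CN(Cc4ccccc4)[C@H](CN3Cc4ccccc4)C2 | intermediate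
15 | (2S,5S)-N1,N4-dibenzyl piperazine macrocycle, ring-A phenol | Oc1ccc2cc1Oc1ccc(cc1)C[C@H]3CN(Cc4ccccc4)[C@H](CN3Cc4ccccc4)C2 | intermediate
16 | 15 with CHO on ring A ortho to the OH | O=Cc1cc2cc(c1O)Oc1ccc(cc1)C[C@H]3CN(Cc4ccccc4)[C@H](CN3Cc4ccccc4)C2 | intermediate
17 | 2,5,6-triaminopyrimidin-4(3H)-one sulfate | Nc1nc(N)c(N)c(=O)[nH]1.OS(=O)(=O)O | starting material
18 | Schiff base of aldehyde 16 with the 5-NH2 of 17 | Nc1nc(N)c(N=Cc2cc3cc(c2O)Oc2ccc(cc2)C[C@H]4CN(Cc5ccccc5)[C@H](CN4Cc5ccccc5)C3)c(=O)[nH]1 | intermediate
19 | N1,N4-dibenzyl guanipiperazine A | Nc1nc2nc(-c3cc4cc(c3O)Oc3ccc(cc3)C[C@H]5CN(Cc6ccccc6)[C@H](CN5Cc6ccccc6)C4)[nH]c2c(=O)[nH]1 | intermediate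
20 | guanipiperazine A | Nc1nc2nc(-c3cc4cc(c3O)Oc3ccc(cc3)C[C@H]3CN[C@H](CN3)C4)[nH]c2c(=O)[nH]1 | target

**Totals**

Total step count: 13. Longest linear sequence: 12 steps (steps 1, 2 and 4 to 13, from compound 1).

**Steps most likely to fail**

Step 7 (Proposed new method). The nosylate may be lost by elimination or by O-alkylation from the enol before the amine is in place, aminomethylation may go twice, or the transannular closure may be too slow. The fallback uses known chemistry and reverses the order of bond formation. It sets out from 9: displacement of the sulfonate with benzylamine (MeCN, rt; SN2 amination of an α-sulfonyloxy amide, inversion) should give the (S)-C5 benzylamino macrolactam ketone F1. Treatment of F1 with aqueous formaldehyde in AcOH/EtOH at 60 °C forms the N4 iminium in place and closes C2–C3 by a classical intramolecular Mannich reaction, again cis-selective through the epimerisable C2. The fallback comes back to the route at 12.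

Step 5. The hindered ortho-methoxy aryl bromide may react too slowly, so that oligomerisation and base-driven enolate chemistry at 100 °C take over. The fallback changes the coupling manifold and sets out from 7: Miyaura borylation (B2pin2, Pd(dppf)Cl2, KOAc, dioxane, 80 °C) should give the aryl pinacol boronate F2. Chan–Lam ring closure of F2 at room temperature (Cu(OAc)2, pyridine, Et3N, 4 Å molecular sieves, O2, CH2Cl2, high dilution) comes back to the route at 8.

Step 13. The guanine may poison the catalyst and the product may be poorly soluble, so that debenzylation stops halfway. The fallback moves the debenzylation forward and switches to acid-labile protection. It sets out from 15: hydrogenolysis (H2, Pd(OH)2/C, AcOH) should give the free bis-secondary amine phenol F3. Boc2O (then brief K2CO3/MeOH to cleave any phenyl carbonate) gives the N1,N4-di-Boc phenol F4. The same ortho-formylation gives the di-Boc salicylaldehyde F5, and the same Traube-type annulation with 17 gives di-Boc guanipiperazine A F6. CF3CO2H/CH2Cl2 then removes both carbamates, and the fallback comes back to the route at 20.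

Further compounds
F1 | step 7 | (S)-C5 benzylamino macrolactam ketone (9 with NHBn in place of the sulfonate, inverted) | c1ccccc1CN[C@H]1Cc2ccc(cc2)Oc2cc(ccc2OC)C(=O)CN(Cc2ccccc2)C1=O
F2 | step 5 | aryl pinacol boronate of 7 (Bpin in place of Br) | O[C@H](Cc1ccc(O)cc1)C(=O)N(Cc1ccccc1)CC(=O)c1ccc(OC)c(c1)B1OC(C)(C)C(C)(C)O1
F3 | step 13 | (2S,5S) guanine-free macrocycle with free N1–H, N4–H and phenol | Oc1ccc2cc1Oc1ccc(cc1)C[C@H]3CN[C@H](CN3)C2
F4 | step 13 | N1,N4-di-Boc derivative of F3 | Oc1ccc2cc1Oc1ccc(cc1)C[C@H]3CN(C(=O)OC(C)(C)C)[C@H](CN3C(=O)OC(C)(C)C)C2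
F5 | step 13 | N1,N4-di-Boc ring-A salicylaldehyde | O=Cc1cc2cc(c1O)Oc1ccc(cc1)C[C@H]3CN(C(=O)OC(C)(C)C)[C@H](CN3C(=O)OC(C)(C)C)C2
F6 | step 13 | N1,N4-di-Boc guanipiperazine A | Nc1nc2nc(-c3cc4cc(c3O)Oc3ccc(cc3)C[C@H]5CN(C(=O)OC(C)(C)C)[C@H](CN5C(=O)OC(C)(C)C)C4)[nH]c2c(=O)[nH]1
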